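## Structural features

Numbering used throughout: ring carbons C1–C9, with C1 carrying the exocyclic CH2, C4=C5 the ring alkene (CH3 on C5), C8 carrying the side chain Ca(CH2OAc)=Cb–Cc=Cd–C(CH3)2OH, and C9 carrying the ester carbon C10.

- The target is one nine-membered carbocycle with an exocyclic methylene on C1, an E trisubstituted C4=C5 alkene, a methyl ester on C9 and a dienyl chain on C8. In the chain, Ca=Cb is Z (CH2OAc cis to Cc) and Cc=Cd is E.
- The two stereocentres, C8 (S) and C9 (R), are adjacent and trans on the ring.
- C8 is permanent once made. C9 is alpha to the ester and allylic to C1=CH2, so it can be lost or inverted through its dienolate.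
- Fragile groups: the beta,gamma-unsaturated ester (prone to conjugation), the primary allylic acetate, and the tertiary doubly allylic alcohol (ionises in acid). When the acetate is absent, the CH2OH on Ca can close onto C10 to a six-membered lactone.
- The real difficulty is the nine-membered ring with an E alkene (strain, entropy), the absolute configuration of C8 next to a fully substituted alkene carbon, and the soft C9 centre.
- The key step exploits the C5–C6 bond. It joins sp2 C5 of the E alkene to the C6–C7 bridge that ends at C8, so C6–C7 can enter as a vinyl group on C8 and C5 as an E iodoalkene.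
- The C1/C9 pair can be stored as a Z tetrasubstituted C1=C9 enoate with CH2SiMe3 on C1. This pre-bends the chain for ring closure and masks both the exocyclic alkene and the acidic C9–H.

## Logic of the disconnections

**25 to 24.** The O–acyl bond of the primary acetate is cut. The acetate is the most labile group, so it goes on last. This leaves a diol whose hydroxyls differ sharply (primary allylic against tertiary). The forward step must acylate only the primary hydroxyl without epimerising C9 or letting that hydroxyl close onto the ester.

**24 to 23.** The C9–H bond and the C1=CH2 pi bond are exchanged for a C1=C9 pi bond and a CH2–Si bond. This removes the epimerisable centre and the reactive 1,1-disubstituted alkene and gives a robust tetrasubstituted enoate. The forward step must cleave C–Si with fluoride, protonate the dienolate at C9 and not at the terminal CH2, and do so on the face of the side chain.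

**23 to 22.** Two O–Si bonds are cut. The hydroxyls must be masked through all organometallic steps, and one fluoride-labile pair keeps the endgame short. The forward step must remove both silyl ethers while keeping the CH2–SiMe3 bond.

**22 to 20 (through 21).** The ring bond C5–C6 is cut. It is the only ring bond between an alkene carbon of fixed geometry and a two-carbon bridge that can come from a vinyl group. The ring disappears without touching C8. The forward step needs hydroboration of one alkene among six, ring closure faster than oligomerisation, and retention of the E geometry.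

**20 to 19.** The C1–CH2Si bond is cut. A tetrasubstituted Z alkene is best drawn from an enol derivative of a beta-keto ester by stereospecific substitution. The forward step must proceed with retention and must leave the alkenyl iodide alone.

**19 to 17 (through 18).** The C1–O bond of the enol triflate is cut back to the ketone. The beta-keto ester is the natural nucleophile for the next cut. The forward step must fix the enolate geometry (oxygen cis to the ester) by chelation.

**17 to 7 plus 16.** The C8–C9 bond is cut. This splits the molecule into two halves of similar size next to the only permanent stereocentre. A branched allylic substitution makes C8 and its vinyl group in one event. The forward step needs attack at the substituted allyl terminus and ligand control of its face.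

**7 to 5 plus 4 (through 6).** The C2–C3 bond is cut. C2 is the terminal carbon of an acetoacetate and C3 an allylic bromide carbon. The forward step must form the dianion completely before the iodoalkene is added.

**4 to 3 to 1 (through 2).** The C–Br bond is traded for C–O, then C–I and C–H are removed across the triple bond. The forward step must add H and metal syn, with the metal on the methyl-bearing carbon, to give the E iodide.

**16 to 15.** The C7=C8 alkene is cut by retro-metathesis. This removes the allylic carbonate and leaves a triene with a terminal vinyl group. The forward step must engage only that vinyl group and give the E alkene.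

**15 to 14 plus 10.** The Cb–Cc bond between two sp2 carbons is cut. Each half then derives from one small alkyne. The forward step must retain geometry in both partners.

**14 to 13 to 11 (through 12).** The O–Si bond is cut, then the Ca–C8 bond and the Cb–I bond across the alkyne. One operation builds the trisubstituted alkene. The forward step must add anti, so that iodine ends cis to CH2O.

**10 to 9 to 8.** The C–B and C–H bonds across the alkyne are cut, then O–Si. The forward step must add syn with boron at the terminus.

## Other disconnections considered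

**Alternative 1:** The ring is traced back to cyclopentanol A1, so that C2–C3 is formed while the cyclopentane bond C5–C9 is broken. Forward, KH with 18-crown-6 gives the potassium alkoxide, the anion-accelerated [3,3] shift expands the ring by four atoms, and PhNTf2 traps the C9 enolate in the same flask as enol triflate A2.
- In its favour: the ring forms in a concerted intramolecular step that needs no dilution and cannot oligomerise. The E C4=C5 alkene follows from a chair-like transition state and the Z C1=C9 geometry is fixed by the ring. A2 is one palladium-catalysed methoxycarbonylation away from the enoate motif of 22, so the chosen endgame could be reused.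
- Where it is equal or better: on ring formation and on the two ring alkenes it equals the chosen plan and is probably better.
- Against it here: A2 has a bare CH2 at C8, the one position that needs the side chain and the permanent stereocentre, and C8 in A2 is not activated for later substitution. The chain would have to sit next to the carbinol in A1. That requires a cyclopentanone with an enolisable alpha centre, a quaternary alpha' centre and a diastereoselective 1,2-addition.
- Comparison: it solves ring and alkenes first and leaves C8 open, whereas the chosen plan fixes C8 by catalysis before any ring exists. The pericyclic step is the more certain closure; the Suzuki closure tolerates the full side chain. It is shorter to the bare carbocycle and longer once C8 is counted.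

**Alternative 2:** The C8–C9 bond is cut and the ring is traced back to the thirteen-membered allylic lactone A3. Forward, enolisation and O-silylation of A3 at low temperature and warming trigger an Ireland–Claisen shift. This forms C8–C9, moves the alkene to Ca=Cb and contracts the lactone to acid A4.
- In its favour: one step creates the ring, both stereocentres and the Ca=Cb geometry, and leaves the exocyclic methylene unmasked.
- Where it is equal or better: on C9 it is better than the chosen plan, which sets C9 only at the end by protonation. Closing a thirteen-membered lactone is also easier than closing a nine-membered carbocycle directly.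
- Against it here: the C8/C9 relationship depends on ketene acetal geometry and on a chair or boat transition state inside a macrocycle, neither of which is easy to predict. Absolute control needs the doubly allylic carbinol ester in A3 to be enantiopure, and that ester is prone to ionisation. Deprotonation at C9 next to C1=CH2 may drift into the conjugated series. A3 still needs its own E C4=C5 alkene and a stereodefined C8=Ca alkene. A4 then needs esterification, desilylation and acetylation.
- Comparison: more is achieved in the key step, at the price of less predictable stereochemistry. The step count is similar or slightly higher.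

**Alternative 3:** The C1–C2 bond is cut and the ring is traced back to iodo aldehyde A5. Forward, CrCl2 with catalytic NiCl2 turns the C1 iodide into a vinylchromium species that adds to the C2 aldehyde (Nozaki–Hiyama–Kishi) and gives allylic alcohol A6.
- In its favour: C8, C9 and every alkene are in place in an open chain before closure. The exocyclic methylene is the iodoalkene itself. The chromium reagent tolerates esters and silyl ethers.
- Where it is equal or better: on chemoselectivity it is at least equal to the chosen plan, and it is better in having C9 set before the ring exists.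
- Against it here: A5 has sp3 C8 and C9 and no Z enoate to pre-bend the chain, so closure of a nine-membered ring competes poorly with intermolecular addition. The aldehyde is beta,gamma-unsaturated and the C9–H of A5 is acidic, so both can isomerise. The C2 hydroxyl of A6 is not in the target and must be removed from an allylic position without moving the exocyclic alkene.
- Comparison: it is weaker on ring closure and costs two or three extra steps for deoxygenation.

Key step: step 13

Remarks before the steps:
- TBS = tert-butyldimethylsilyl, TES = triethylsilyl.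
- C8 keeps one spatial arrangement from 17 to 25. Its label reads S in 17, 24 and 25 and R in 18–23 only because C9 changes between sp3 and sp2 and so changes rank.
- Assumption: the iridium catalyst of step 10 shows its usual sense of induction, under which the (Ra,Rc,Rc) ligand gives the S product when the allyl substituent outranks the nucleophile carbon. The antipodal ligand is used if the crowded terminus reverses this.

## Route

Step 1
Reactants: 1 but-2-yn-1-ol
Product: 3 (2E)-3-iodobut-2-en-1-ol, via alkenylzirconocene chloride 2 (not isolated)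
Conditions: Cp2Zr(H)Cl (2.2 equiv), THF, 0 °C to rt; then I2, −78 to 0 °C
Reagents that add atoms: iodine, [I][I]
Why: Hydrozirconation–iodination: H and Zr add syn, and with excess hydride the metal settles on the less hindered methyl-bearing carbon; iodinolysis with retention gives the E iodide. Trans-hydroalumination with NaAlH2(OCH2CH2OMe)2 would give the Z isomer, which cannot lead to the E ring alkene.

Step 2
Reactants: 3 (2E)-3-iodobut-2-en-1-ol
Product: 4 (2E)-1-bromo-3-iodobut-2-ene
Conditions: CBr4, PPh3, CH2Cl2, 0 °C
Reagents that add atoms: carbon tetrabromide, BrC(Br)(Br)Br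
Why: Appel reaction of a primary allylic alcohol under neutral conditions; the alkenyl iodide and the alkene geometry are untouched.

Step 3
Reactants: 5 methyl acetoacetate; 4 (2E)-1-bromo-3-iodobut-2-ene
Product: 7 methyl (6E)-7-iodo-3-oxooct-6-enoate, via acetoacetate dianion 6 (not isolated)
Conditions: NaH, THF, 0 °C; n-BuLi, 0 °C; then 4, 0 °C to rt; aq NH4Cl
Reagents that add atoms: none
Why: Alkylation of the acetoacetate dianion at its more basic terminal carbon by an allylic bromide; n-BuLi is consumed before the iodoalkene is added, so no iodine–lithium exchange can occur.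

Step 4
Reactants: 8 2-methylbut-3-yn-2-ol
Product: 9 triethyl[(2-methylbut-3-yn-2-yl)oxy]silane
Conditions: Et3SiOTf, 2,6-lutidine, CH2Cl2, −78 to 0 °C
Reagents that add atoms: triethylsilyl trifluoromethanesulfonate, CC[Si](CC)(CC)OS(=O)(=O)C(F)(F)F
Why: Silylation of a tertiary alcohol with a silyl triflate and a hindered base.

Step 5
Reactants: 9 triethyl[(2-methylbut-3-yn-2-yl)oxy]silane
Product: 10 triethyl{[(3E)-2-methyl-4-(4,4,5,5-tetramethyl-1,3,2-dioxaborolan-2-yl)but-3-en-2-yl]oxy}silane
Conditions: pinacolborane, Cp2Zr(H)Cl (5 mol %), Et3N (10 mol %), neat, 60 °C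
Reagents that add atoms: pinacolborane, CC1(C)OBOC1(C)C
Why: Zirconium-catalysed hydroboration of a terminal alkyne: syn addition with boron at the terminus gives the E alkenylboronate.

Step 6
Reactants: 11 prop-2-yn-1-ol
Product: 13 (2Z)-2-(iodomethylidene)but-3-en-1-ol, via chelated alkenylmagnesium bromide 12 (not isolated)
Conditions: CH2=CHMgBr (2.5 equiv), CuI (10 mol %), THF, −10 °C to rt; then I2, −40 to 0 °C
Reagents that add atoms: vinylmagnesium bromide, C=C[Mg]Br; iodine, [I][I]
Why: CuI-catalysed anti-carbomagnesiation of the propargylic alkoxide: the vinyl group adds to the internal carbon (Ca) and magnesium ends on the terminal carbon in a five-membered alkoxide chelate, cis to CH2O. Iodinolysis with retention gives the iodide cis to CH2OH, which is the Ca=Cb geometry of the target.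

Step 7
Reactants: 13 (2Z)-2-(iodomethylidene)but-3-en-1-ol
Product: 14 tert-butyl{[(2Z)-2-(iodomethylidene)but-3-en-1-yl]oxy}dimethylsilane
Conditions: TBSCl, imidazole, CH2Cl2, 0 °C to rt
Reagents that add atoms: tert-butyldimethylsilyl chloride, CC(C)(C)[Si](C)(C)Cl
Why: Standard silylation of a primary alcohol; a TBS ether cannot ionise in the later iridium step, unlike an allylic ester.

Step 8
Reactants: 14 tert-butyl{[(2Z)-2-(iodomethylidene)but-3-en-1-yl]oxy}dimethylsilane; 10 triethyl{[(3E)-2-methyl-4-(4,4,5,5-tetramethyl-1,3,2-dioxaborolan-2-yl)but-3-en-2-yl]oxy}silane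
Product: 15 (3Z,5E)-3-(TBSOCH2)-7-methyl-7-(TESO)octa-1,3,5-triene
Conditions: PdCl2(dppf) (5 mol %), K3PO4, THF/H2O, 45 °C
Reagents that add atoms: none
Why: Suzuki–Miyaura alkenyl–alkenyl coupling forms Cb–Cc with retention in both partners, giving Cc cis to CH2OTBS and an E Cc=Cd alkene.

Step 9
Reactants: 15 (3Z,5E)-3-(TBSOCH2)-7-methyl-7-(TESO)octa-1,3,5-triene
Product: 16 methyl (2E,4Z,6E)-4-(TBSOCH2)-8-methyl-8-(TESO)nona-2,4,6-trien-1-yl carbonate
Conditions: allyl methyl carbonate (5 equiv), second-generation Hoveyda–Grubbs catalyst (5 mol %), CH2Cl2, 40 °C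
Reagents that add atoms: allyl methyl carbonate, C=CCOC(=O)OC
Why: Olefin cross metathesis at the only monosubstituted alkene; the trisubstituted Ca=Cb alkene and the Cc=Cd alkene next to a quaternary carbon do not engage. The conjugated product should form mainly as the E isomer.

Step 10
Reactants: 16 methyl (2E,4Z,6E)-4-(TBSOCH2)-8-methyl-8-(TESO)nona-2,4,6-trien-1-yl carbonate; 7 methyl (6E)-7-iodo-3-oxooct-6-enoate
Product: 17 methyl (6E)-2-[(3S,4Z,6E)-4-(TBSOCH2)-8-methyl-8-(TESO)nona-1,4,6-trien-3-yl]-7-iodo-3-oxooct-6-enoate (both C2 epimers)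
Conditions: [Ir(cod)Cl]2 (2 mol %), (Ra,Rc,Rc)-O,O′-(1,1′-binaphthyl-2,2′-diyl)-N,N-bis(1-phenylethyl)phosphoramidite (4 mol %), 1,5,7-triazabicyclo[4.4.0]dec-5-ene (8 mol %), THF, rt to 40 °C
Reagents that add atoms: none
Why: Iridium-catalysed asymmetric allylic alkylation: the cyclometallated iridium–phosphoramidite complex ionises the linear carbonate and the enolate of 7 attacks the substituted allyl terminus, giving the branched product with a vinyl group on C8. C8 is set by the ligand-controlled face of the allyl. C9 forms as a mixture of no consequence, because it becomes sp2 in step 11.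

Step 11
Reactants: 17 methyl (6E)-2-[(3S,4Z,6E)-4-(TBSOCH2)-8-methyl-8-(TESO)nona-1,4,6-trien-3-yl]-7-iodo-3-oxooct-6-enoate
Product: 19 methyl (2Z,6E)-2-[(3R,4Z,6E)-4-(TBSOCH2)-8-methyl-8-(TESO)nona-1,4,6-trien-3-yl]-7-iodo-3-(trifluoromethanesulfonyloxy)octa-2,6-dienoate, via chelated lithium enolate 18 (not isolated)
Conditions: LiN(SiMe3)2, THF, −78 °C; then N-(5-chloropyridin-2-yl)bis(trifluoromethanesulfonimide), −78 to 0 °C
Reagents that add atoms: N-(5-chloropyridin-2-yl)bis(trifluoromethanesulfonimide), Clc1ccc(nc1)N(S(=O)(=O)C(F)(F)F)S(=O)(=O)C(F)(F)F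
Why: Enol triflate formation from a beta-keto ester under chelation control: lithium bridges the enolate and ester oxygens, so O-sulfonylation gives the triflate cis to CO2Me (Z), the geometry that puts C2 and C8 on the same side of C1=C9.

Step 12
Reactants: 19 methyl (2Z,6E)-2-[(3R,4Z,6E)-4-(TBSOCH2)-8-methyl-8-(TESO)nona-1,4,6-trien-3-yl]-7-iodo-3-(trifluoromethanesulfonyloxy)octa-2,6-dienoate
Product: 20 methyl (2Z,6E)-2-[(3R,4Z,6E)-4-(TBSOCH2)-8-methyl-8-(TESO)nona-1,4,6-trien-3-yl]-7-iodo-3-[(trimethylsilyl)methyl]octa-2,6-dienoate
Conditions: (Me3SiCH2)2CuLi (from Me3SiCH2Li and CuI), THF, −78 to −40 °C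
Reagents that add atoms: (trimethylsilyl)methyllithium, C[Si](C)(C)C[Li]
Why: Cuprate addition–elimination at the beta-carbon of a beta-triflyloxy enoate with retention of alkene geometry. The activated triflate reacts at −78 °C, well below the temperature at which an unactivated alkenyl iodide couples or exchanges.

Step 13
Reactants: 20 methyl (2Z,6E)-2-[(3R,4Z,6E)-4-(TBSOCH2)-8-methyl-8-(TESO)nona-1,4,6-trien-3-yl]-7-iodo-3-[(trimethylsilyl)methyl]octa-2,6-dienoate
Product: 22 methyl (1Z,5E,9R)-9-[(2Z,4E)-1-(TBSO)-6-methyl-6-(TESO)hepta-2,4-dien-2-yl]-6-methyl-2-[(trimethylsilyl)methyl]cyclonona-1,5-diene-1-carboxylate, via B-alkyl-9-borabicyclononane 21 (not isolated)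
Conditions: 9-BBN dimer, THF, 0 °C to rt; then slow addition to PdCl2(dppf) (20 mol %), AsPh3 (40 mol %), Cs2CO3, THF/DMF/H2O, 50 °C, final concentration about 2 mM
Reagents that add atoms: none
Why: 9-BBN adds anti-Markovnikov to the only monosubstituted alkene, the C8 vinyl group; the conjugated diene, the tetrasubstituted enoate and the iodoalkene are far slower, so primary alkylborane 21 results. Zerovalent palladium then inserts into the C5–I bond with retention of the E geometry, base-assisted transmetalation moves the C6 alkyl group from boron to divalent palladium, and reductive elimination forms the sp2–sp3 C5–C6 bond. The closest known reaction type is the intramolecular B-alkyl Suzuki–Miyaura coupling used to close medium rings that contain an E trisubstituted alkene. The nine-membered ring closes through a ten-membered palladacycle that contracts on reductive elimination, with both ends of the new bond inside the ring (endo closure). No stereocentre is created: C8 is untouched and the C4=C5 geometry is inherited from the iodide. Closure is favoured over oligomerisation by slow addition at high dilution and by the Z C1=C9 enoate and the E iodoalkene, which hold the chain in the turn the ring needs. The enoate also keeps C9 non-acidic under the basic coupling and hides the future exocyclic alkene from the borane. The wide-bite-angle dppf ligand speeds reductive elimination relative to beta-hydride elimination of the alkylpalladium intermediate.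

Step 14
Reactants: 22 methyl (1Z,5E,9R)-9-[(2Z,4E)-1-(TBSO)-6-methyl-6-(TESO)hepta-2,4-dien-2-yl]-6-methyl-2-[(trimethylsilyl)methyl]cyclonona-1,5-diene-1-carboxylate
Product: 23 methyl (1Z,5E,9R)-9-[(2Z,4E)-1,6-dihydroxy-6-methylhepta-2,4-dien-2-yl]-6-methyl-2-[(trimethylsilyl)methyl]cyclonona-1,5-diene-1-carboxylate
Conditions: HF·pyridine, pyridine, THF, 0 °C to rt
Reagents that add atoms: none
Why: Buffered HF cleaves the primary TBS and tertiary TES ethers through protonated oxygen. The CH2–SiMe3 bond stays, because its cleavage needs nucleophilic fluoride and a carbanion leaving group, and the hindered conjugated enoate resists attack by the freed hydroxyl.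

Step 15
Reactants: 23 methyl (1Z,5E,9R)-9-[(2Z,4E)-1,6-dihydroxy-6-methylhepta-2,4-dien-2-yl]-6-methyl-2-[(trimethylsilyl)methyl]cyclonona-1,5-diene-1-carboxylate
Product: 24 methyl (1R,2S,5E)-2-[(2Z,4E)-1,6-dihydroxy-6-methylhepta-2,4-dien-2-yl]-5-methyl-9-methylidenecyclonon-5-ene-1-carboxylate
Conditions: Bu4N[Ph3SiF2], THF, 0 °C to rt; then AcOH, 0 °C
Reagents that add atoms: none
Why: Deconjugative protodesilylation of a gamma-silyl enoate: fluoride attacks silicon and expels the ester dienolate, which is protonated at its alpha-carbon C9 and leaves the exocyclic C1=CH2 alkene. C9 is set by internal delivery: the free CH2OH on Ca, hydrogen-bonded to the dienolate, hands over its proton through a six-membered arrangement on the ring face that carries the side chain, so the ester ends trans to the side chain. Acetic acid then neutralises the alkoxide before it can add to the ester.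

Step 16
Reactants: 24 methyl (1R,2S,5E)-2-[(2Z,4E)-1,6-dihydroxy-6-methylhepta-2,4-dien-2-yl]-5-methyl-9-methylidenecyclonon-5-ene-1-carboxylate
Product: 25 methyl (1R,2S,5E)-2-[(2Z,4E)-1-(acetyloxy)-6-hydroxy-6-methylhepta-2,4-dien-2-yl]-5-methyl-9-methylidenecyclonon-5-ene-1-carboxylate
Conditions: Ac2O, pyridine, CH2Cl2, 0 °C
Reagents that add atoms: acetic anhydride, CC(=O)OC(C)=O
Why: Acylation of the unhindered primary allylic hydroxyl; the tertiary hydroxyl does not react under these conditions, and the weak base at 0 °C neither epimerises C9 nor moves the exocyclic alkene.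

## Compound list

1 | but-2-yn-1-ol | CC#CCO | starting material
2 | (E)-alkenylzirconocene chloride with zirconium on C3 and a zirconocene alkoxide on oxygen (formed in the flask) | C/C(=C\CO[Zr](Cl)(C1C=CC=C1)C1C=CC=C1)[Zr](Cl)(C1C=CC=C1)C1C=CC=C1 | intermediate
3 | (2E)-3-iodobut-2-en-1-ol | C/C(I)=C\CO | intermediate
4 | (2E)-1-bromo-3-iodobut-2-ene | C/C(I)=C\CBr | intermediate
5 | methyl acetoacetate | CC(=O)CC(=O)OC | starting material
6 | sodium lithium dianion of methyl acetoacetate (formed in the flask) | C=C([O-])C=C([O-])OC.[Na+].[Li+] | intermediate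
7 | methyl (6E)-7-iodo-3-oxooct-6-enoate | COC(=O)CC(=O)CC/C=C(\C)I | intermediate
8 | 2-methylbut-3-yn-2-ol | CC(C)(O)C#C | starting material
9 | triethyl[(2-methylbut-3-yn-2-yl)oxy]silane | CC[Si](CC)(CC)OC(C)(C)C#C | intermediate
10 | triethyl{[(3E)-2-methyl-4-(4,4,5,5-tetramethyl-1,3,2-dioxaborolan-2-yl)but-3-en-2-yl]oxy}silane | CC[Si](CC)(CC)OC(C)(C)/C=C/B1OC(C)(C)C(C)(C)O1 | intermediate
11 | prop-2-yn-1-ol | OCC#C | starting material
12 | (Z)-alkenylmagnesium bromide chelated by its bromomagnesium alkoxide (formed in the flask) | Br[Mg]/C=C(\CO[Mg]Br)C=C | intermediate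
13 | (2Z)-2-(iodomethylidene)but-3-en-1-ol | I/C=C(\CO)C=C | intermediate
14 | tert-butyl{[(2Z)-2-(iodomethylidene)but-3-en-1-yl]oxy}dimethylsilane | I/C=C(\CO[Si](C)(C)C(C)(C)C)C=C | intermediate
15 | (3Z,5E)-3-(TBSOCH2)-7-methyl-7-(TESO)octa-1,3,5-triene | C=C/C(=C/C=C/C(C)(C)O[Si](CC)(CC)CC)CO[Si](C)(C)C(C)(C)C | intermediate
16 | methyl (2E,4Z,6E)-4-(TBSOCH2)-8-methyl-8-(TESO)nona-2,4,6-trien-1-yl carbonate | COC(=O)OC/C=C/C(=C/C=C/C(C)(C)O[Si](CC)(CC)CC)CO[Si](C)(C)C(C)(C)C | intermediate
17 | methyl (6E)-2-[(3S,4Z,6E)-4-(TBSOCH2)-8-methyl-8-(TESO)nona-1,4,6-trien-3-yl]-7-iodo-3-oxooct-6-enoate (both C2 epimers) | COC(=O)C(C(=O)CC/C=C(\C)I)[C@H](C=C)/C(=C/C=C/C(C)(C)O[Si](CC)(CC)CC)CO[Si](C)(C)C(C)(C)C | intermediate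
18 | chelated lithium (Z)-enolate of 17 (formed in the flask) | [Li+].[O-]/C(CC/C=C(\C)I)=C(\C(=O)OC)[C@H](C=C)/C(=C/C=C/C(C)(C)O[Si](CC)(CC)CC)CO[Si](C)(C)C(C)(C)C | intermediate
19 | methyl (2Z,6E)-2-[(3R,4Z,6E)-4-(TBSOCH2)-8-methyl-8-(TESO)nona-1,4,6-trien-3-yl]-7-iodo-3-(trifluoromethanesulfonyloxy)octa-2,6-dienoate | O=S(=O)(O/C(CC/C=C(\C)I)=C(\C(=O)OC)[C@H](C=C)/C(=C/C=C/C(C)(C)O[Si](CC)(CC)CC)CO[Si](C)(C)C(C)(C)C)C(F)(F)F | intermediate
20 | methyl (2Z,6E)-2-[(3R,4Z,6E)-4-(TBSOCH2)-8-methyl-8-(TESO)nona-1,4,6-trien-3-yl]-7-iodo-3-[(trimethylsilyl)methyl]octa-2,6-dienoate | C[Si](C)(C)C/C(CC/C=C(\C)I)=C(\C(=O)OC)[C@H](C=C)/C(=C/C=C/C(C)(C)O[Si](CC)(CC)CC)CO[Si](C)(C)C(C)(C)C | intermediate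
21 | B-alkyl-9-borabicyclo[3.3.1]nonane from 20, boron on the terminal carbon of the former vinyl group (formed in the flask) | C[Si](C)(C)C/C(CC/C=C(\C)I)=C(\C(=O)OC)[C@H](CCB1C2CCCC1CCC2)/C(=C/C=C/C(C)(C)O[Si](CC)(CC)CC)CO[Si](C)(C)C(C)(C)C | intermediate
22 | methyl (1Z,5E,9R)-9-[(2Z,4E)-1-(TBSO)-6-methyl-6-(TESO)hepta-2,4-dien-2-yl]-6-methyl-2-[(trimethylsilyl)methyl]cyclonona-1,5-diene-1-carboxylate | C[Si](C)(C)C/C1=C(\C(=O)OC)[C@@H](/C(=C/C=C/C(C)(C)O[Si](CC)(CC)CC)CO[Si](C)(C)C(C)(C)C)CC/C(C)=C/CC1 | intermediate
23 | methyl (1Z,5E,9R)-9-[(2Z,4E)-1,6-dihydroxy-6-methylhepta-2,4-dien-2-yl]-6-methyl-2-[(trimethylsilyl)methyl]cyclonona-1,5-diene-1-carboxylate | C[Si](C)(C)C/C1=C(\C(=O)OC)[C@@H](/C(=C/C=C/C(C)(C)O)CO)CC/C(C)=C/CC1 | intermediate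
24 | methyl (1R,2S,5E)-2-[(2Z,4E)-1,6-dihydroxy-6-methylhepta-2,4-dien-2-yl]-5-methyl-9-methylidenecyclonon-5-ene-1-carboxylate | C=C1CC/C=C(\C)CC[C@H](/C(=C/C=C/C(C)(C)O)CO)[C@H]1C(=O)OC | intermediate
25 | methyl (1R,2S,5E)-2-[(2Z,4E)-1-(acetyloxy)-6-hydroxy-6-methylhepta-2,4-dien-2-yl]-5-methyl-9-methylidenecyclonon-5-ene-1-carboxylate | C=C1CC/C=C(\C)CC[C@H](/C(=C/C=C/C(C)(C)O)COC(C)=O)[C@H]1C(=O)OC | target

## Step count and least certain steps

Total step count: 16. Longest linear sequence: 11 steps (steps 6–9, then 10–16, starting from 11).

**Step 13 (key step).** Intermolecular coupling may outrun closure of the strained ring. The alkylpalladium intermediate may also undergo protodeboronation or beta-hydride elimination, and the borane may be consumed at a second alkene. Fallback, from 20 back to 22: hydroboration with 9-BBN and oxidation with NaBO3 give the primary alcohol in which the vinyl group has become CH2CH2OH, F1. I2, PPh3 and imidazole convert it into the primary iodide F2. Zn dust with LiCl inserts into the alkyl C–I bond much faster than into the alkenyl C–I bond. Pd2(dba)3 with tri(2-furyl)phosphine at high dilution then closes the same C5–C6 bond by intramolecular Negishi coupling to give 22.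

**Step 10.** Attack at the unsubstituted allyl terminus, or poor facial selectivity, is possible because the reacting terminus carries a fully substituted alkenyl carbon. A second allylation of the product is also conceivable. Fallback, from 16 and 5 back to 17: the same iridium catalyst is used with the small nucleophile 5, giving the allylated acetoacetate F3. Its dianion (LiN(iPr)2, 2.2 equiv, THF, −78 to 0 °C) is then alkylated at the terminal carbon with 4 to give 17. The complexity is thus moved from the nucleophile to a later, well-behaved alkylation.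

**Step 9.** Turnover may be slow because the ruthenium carbene sits on a dienyl terminus. Secondary metathesis and erosion of E selectivity are also possible. Fallback, from 9 and 11 back to 16, without metathesis:
- Cp2Zr(H)Cl then I2 converts 9 into the (E)-alkenyl iodide F4.
- Sonogashira coupling with 11 (PdCl2(PPh3)2, CuI, Et3N) gives the enynol F5.
- Hydroxyl-directed syn hydrostannation (Bu3SnH, PdCl2(PPh3)2) places tin on the carbon next to the carbinol, giving dienylstannane F6.
- TBSCl and imidazole give its silyl ether F7.
- Stille coupling with (E)-3-iodoprop-2-en-1-ol (Pd(PPh3)4, CuI, CsF, DMF) gives trienol F8.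
- Methyl chloroformate and pyridine convert F8 into 16.

**Step 11.** Partial loss of chelation control at the crowded enolate would give a mixture of alkene isomers, and only the Z series can cyclise. Fallback, from 17 back to 20: NaH in Et2O and ClP(O)(OEt)2 give the Z enol phosphate F9 through the sodium chelate. Its displacement with (Me3SiCH2)2CuLi proceeds with retention to give 20.

**Step 15.** An external proton source may outpace internal delivery and give poor facial selectivity at C9. The freed alkoxide may close onto the ester to a six-membered lactone. The exocyclic alkene may drift back into conjugation if the basic stage is prolonged. Fallback, from 23 back to 25: acetylation first (Ac2O, pyridine) gives the acetate F10, which has no free primary hydroxyl. Bu4NF buffered with AcOH then effects the deconjugative protodesilylation and gives 25 directly. Control of C9 then rests on the external proton donor and, if needed, on a short base equilibration (DBU) that the acetate tolerates.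

## Further compounds

F1 | step 13 | methyl (2Z,6E)-2-[(3R,4Z,6E)-4-(TBSOCH2)-1-hydroxy-8-methyl-8-(TESO)nona-4,6-dien-3-yl]-7-iodo-3-[(trimethylsilyl)methyl]octa-2,6-dienoate | C[Si](C)(C)C/C(CC/C=C(\C)I)=C(\C(=O)OC)[C@H](CCO)/C(=C/C=C/C(C)(C)O[Si](CC)(CC)CC)CO[Si](C)(C)C(C)(C)C
F2 | step 13 | methyl (2Z,6E)-2-[(3R,4Z,6E)-4-(TBSOCH2)-1-iodo-8-methyl-8-(TESO)nona-4,6-dien-3-yl]-7-iodo-3-[(trimethylsilyl)methyl]octa-2,6-dienoate | C[Si](C)(C)C/C(CC/C=C(\C)I)=C(\C(=O)OC)[C@H](CCI)/C(=C/C=C/C(C)(C)O[Si](CC)(CC)CC)CO[Si](C)(C)C(C)(C)C
F3 | step 10 | methyl (3S,4Z,6E)-2-acetyl-3-ethenyl-4-(TBSOCH2)-8-methyl-8-(TESO)nona-4,6-dienoate (both C2 epimers) | COC(=O)C(C(C)=O)[C@H](C=C)/C(=C/C=C/C(C)(C)O[Si](CC)(CC)CC)CO[Si](C)(C)C(C)(C)C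
F4 | step 9 | triethyl{[(3E)-4-iodo-2-methylbut-3-en-2-yl]oxy}silane | CC[Si](CC)(CC)OC(C)(C)/C=C/I
F5 | step 9 | (4E)-6-methyl-6-(TESO)hept-4-en-2-yn-1-ol | OCC#C/C=C/C(C)(C)O[Si](CC)(CC)CC
F6 | step 9 | (2E,4E)-6-methyl-2-(tributylstannyl)-6-(TESO)hepta-2,4-dien-1-ol | CCCC[Sn](CCCC)(CCCC)/C(CO)=C/C=C/C(C)(C)O[Si](CC)(CC)CC
F7 | step 9 | tert-butyldimethylsilyl ether of F6 | CCCC[Sn](CCCC)(CCCC)/C(CO[Si](C)(C)C(C)(C)C)=C/C=C/C(C)(C)O[Si](CC)(CC)CC
F8 | step 9 | (2E,4Z,6E)-4-(TBSOCH2)-8-methyl-8-(TESO)nona-2,4,6-trien-1-ol | OC/C=C/C(=C/C=C/C(C)(C)O[Si](CC)(CC)CC)CO[Si](C)(C)C(C)(C)C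
F9 | step 11 | methyl (2Z,6E)-3-[(diethoxyphosphoryl)oxy]-2-[(3R,4Z,6E)-4-(TBSOCH2)-8-methyl-8-(TESO)nona-1,4,6-trien-3-yl]-7-iodoocta-2,6-dienoate | CCOP(=O)(OCC)O/C(CC/C=C(\C)I)=C(\C(=O)OC)[C@H](C=C)/C(=C/C=C/C(C)(C)O[Si](CC)(CC)CC)CO[Si](C)(C)C(C)(C)C
F10 | step 15 | methyl (1Z,5E,9R)-9-[(2Z,4E)-1-(acetyloxy)-6-hydroxy-6-methylhepta-2,4-dien-2-yl]-6-methyl-2-[(trimethylsilyl)methyl]cyclonona-1,5-diene-1-carboxylate | C[Si](C)(C)C/C1=C(\C(=O)OC)[C@@H](/C(=C/C=C/C(C)(C)O)COC(C)=O)CC/C(C)=C/CC1
A1 | alternative 1 | 2-ethenyl-2-methyl-1-[3-(trimethylsilyl)prop-1-en-2-yl]cyclopentan-1-ol (racemic, relative configuration left open) | C=CC1(C)CCCC1(O)C(=C)C[Si](C)(C)C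
A2 | alternative 1 | (1Z,5E)-6-methyl-2-[(trimethylsilyl)methyl]cyclonona-1,5-dien-1-yl trifluoromethanesulfonate | C[Si](C)(C)C/C1=C(\OS(=O)(=O)C(F)(F)F)CCC/C(C)=C/CC1
A3 | alternative 2 | (7E)-12-(TBSOCH2)-8-methyl-4-methylidene-13-[(1E)-3-methyl-3-(TESO)but-1-en-1-yl]oxacyclotrideca-7,11-dien-2-one (C11=C12 geometry and C13 configuration left open) | O=C1CC(=C)CC/C=C(\C)CCC=C(CO[Si](C)(C)C(C)(C)C)C(/C=C/C(C)(C)O[Si](CC)(CC)CC)O1
A4 | alternative 2 | (1R,2S,5E)-2-[(2Z,4E)-1-(TBSO)-6-methyl-6-(TESO)hepta-2,4-dien-2-yl]-5-methyl-9-methylidenecyclonon-5-ene-1-carboxylic acid | C=C1CC/C=C(\C)CC[C@H](/C(=C/C=C/C(C)(C)O[Si](CC)(CC)CC)CO[Si](C)(C)C(C)(C)C)[C@H]1C(=O)O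
A5 | alternative 3 | methyl (6E)-2-(1-iodoethenyl)-3-[(2Z,4E)-1-(TBSO)-6-methyl-6-(TESO)hepta-2,4-dien-2-yl]-6-methyl-9-oxonon-6-enoate (C2 and C3 arranged as C9 and C8 of 25) | O=CC/C=C(\C)CC[C@H](/C(=C/C=C/C(C)(C)O[Si](CC)(CC)CC)CO[Si](C)(C)C(C)(C)C)[C@H](C(I)=C)C(=O)OC
A6 | alternative 3 | methyl (1R,2S,5E)-8-hydroxy-2-[(2Z,4E)-1-(TBSO)-6-methyl-6-(TESO)hepta-2,4-dien-2-yl]-5-methyl-9-methylidenecyclonon-5-ene-1-carboxylate (one C8 epimer drawn) | C=C1[C@@H](O)C/C=C(\C)CC[C@H](/C(=C/C=C/C(C)(C)O[Si](CC)(CC)CC)CO[Si](C)(C)C(C)(C)C)[C@H]1C(=O)OC
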